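The oxan-2-one ring is read as a hidden cyclopropane: ring carbon C6 bears the ring oxygen O1 and sits next to C7, whose methyl group (C7a) is the third cyclopropane carbon. In the key step divalent mercury opens a trans-cyclopropane (C6, C7, C7a) whose tert-butyl ester carbonyl lies three carbons from C6; the ester oxygen attacks C6 with inversion and closes the δ-lactone through the O1–C6 bond, and tin hydride turns CH2Hg into the C7 methyl. One catalytic alkenylzinc addition sets C5; C6 and C7 are relayed from it by an anti-selective cyclopropanation. The dienoate is then built on O5 by phosphonoacetylation and olefination with a separately made enal.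

Key step: step 6

Remark: atoms are labelled O1, C2 (carbonyl), C3, C4, C5 (acyloxy carbon), C6 in the ring, C7 to C13 along the side chain and C7a for the methyl on C7; it is assumed that an (E)-allylic silyl ether is cyclopropanated anti to the silyloxy group, as is known for this substrate class.

Step 1
Reactants: 1 (S)-3-bromo-2-methylpropan-1-ol
Product: 2 (S)-1-bromo-3-chloro-2-methylpropane
Conditions: NCS, PPh3, CH2Cl2, 0 °C to rt
Reagents that add atoms: N-chlorosuccinimide, O=C1CCC(=O)N1Cl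
Why: Appel-type chlorination, in which chloride displaces the alkoxyphosphonium ion at the primary carbon under neutral conditions, so the bromide and the stereocentre (not a reacting atom) stay untouched and the two arms remain different.

Step 2
Reactants: 2 (S)-1-bromo-3-chloro-2-methylpropane
Product: 3 (R)-5-chloro-4-methylpent-1-yne
Conditions: HC≡CLi·H2NCH2CH2NH2, DMSO, 15 °C
Reagents that add atoms: lithium acetylide–ethylenediamine complex, [Li+].[C-]#C.NCCN
Why: SN2 alkylation of acetylide, in which the primary bromide reacts far faster than the primary chloride, so C8 is joined to the future C6 and C7 and the chloride is kept as an inert C10 handle.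

Step 3
Reactants: 3 (R)-5-chloro-4-methylpent-1-yne; 4 tert-butyl 4-oxobutanoate
Product: 7 tert-butyl (4R,5E,8R)-9-chloro-4-hydroxy-8-methylnon-5-enoate, via alkenylborane 5 (not isolated), via alkenylzinc 6 (not isolated)
Conditions: Cy2BH, toluene, 0 °C to rt; Me2Zn, −78 °C; (−)-MIB (4 mol%), then 4, −20 to 0 °C; aq. NH4Cl
Reagents that add atoms: none
Why: syn hydroboration gives the (E)-alkenylborane, boron-to-zinc exchange the alkenylzinc, and the amino-alcohol-catalysed enantioselective alkenylzinc addition to the aldehyde sets C5, (−)-3-exo-morpholinoisoborneol being expected to deliver the alkenyl group to the Si face to give the (R)-alcohol.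

Step 4
Reactants: 7 tert-butyl (4R,5E,8R)-9-chloro-4-hydroxy-8-methylnon-5-enoate
Product: 8 tert-butyl (4R,5E,8R)-4-[(tert-butyldimethylsilyl)oxy]-9-chloro-8-methylnon-5-enoate
Conditions: TBSCl, imidazole, DMF, rt
Reagents that add atoms: tert-butyldimethylsilyl chloride, CC(C)(C)[Si](C)(C)Cl
Why: standard silylation of the secondary allylic alcohol, which removes the zinc-directing hydroxyl group before step 5 and gives a non-participating group for step 6.

Step 5
Reactants: 8 tert-butyl (4R,5E,8R)-4-[(tert-butyldimethylsilyl)oxy]-9-chloro-8-methylnon-5-enoate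
Product: 9 tert-butyl (4R)-4-[(tert-butyldimethylsilyl)oxy]-4-{(1S,2R)-2-[(2R)-3-chloro-2-methylpropyl]cyclopropyl}butanoate (trans-cyclopropane, anti to the silyloxy group)
Conditions: Et2Zn, CF3CO2H, CH2I2, CH2Cl2, 0 °C; then 8, 0 °C to rt
Reagents that add atoms: diiodomethane, ICI
Why: Simmons–Smith cyclopropanation with the trifluoroacetate-modified zinc carbenoid, whose stereospecific syn addition turns the (E)-alkene into the trans-cyclopropane and which, lacking a zinc alkoxide to direct it, should add anti to the bulky silyloxy group in the conformer with C5–H eclipsing the alkene, so that C6 and C7 are set from C5.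

Step 6
Reactants: 9 tert-butyl (4R)-4-[(tert-butyldimethylsilyl)oxy]-4-{(1S,2R)-2-[(2R)-3-chloro-2-methylpropyl]cyclopropyl}butanoate
Product: 11 (5R,6R)-5-[(tert-butyldimethylsilyl)oxy]-6-[(2R,4R)-5-chloro-4-methylpentan-2-yl]oxan-2-one, via organomercury trifluoroacetate 10 (not isolated)
Conditions: Hg(OCOCF3)2, CH2Cl2, 0 °C to rt; solvent switch to THF; n-Bu3SnH, AIBN (cat.), 50 °C
Reagents that add atoms: none
Why: Electrophilic divalent mercury attacks the unsubstituted cyclopropane carbon C7a and the C6–C7a bond breaks as the ester carbonyl oxygen adds to C6 from the rear, after which the dialkoxycarbenium ion loses 2-methylpropene and tin hydride replaces mercury by hydrogen, so the former ring CH2 becomes the C7 methyl. The closest known reaction type is the mercury-mediated ring opening of cyclopropylcarbinyl derivatives by neighbouring oxygen nucleophiles, an oxymercuration–demercuration carried over from alkenes to a strained sigma bond. The oxan-2-one ring closes in a 6-exo-tet mode, the breaking C6–C7a bond lying outside the new ring. C6 is set by stereospecific inversion and is therefore controlled by the cyclopropane configuration, while C7 keeps its configuration and C5 is a spectator. The step needs regioselectivity for C6 over C7: attack at C7 would need a seven-membered ring or external trifluoroacetate, so the six-membered tether should prevail although the C5 silyloxy group lowers the electron density at C6. Chemoselectivity is secured by keeping every alkene out of the substrate, and the silyl ether and the alkyl chloride do not participate.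

Step 7
Reactants: 11 (5R,6R)-5-[(tert-butyldimethylsilyl)oxy]-6-[(2R,4R)-5-chloro-4-methylpentan-2-yl]oxan-2-one
Product: 12 (5R,6R)-5-[(tert-butyldimethylsilyl)oxy]-6-[(2R,4R)-5-iodo-4-methylpentan-2-yl]oxan-2-one
Conditions: NaI, butan-2-one, 80 °C
Reagents that add atoms: sodium iodide, [Na+].[I-]
Why: Finkelstein exchange (SN2) at the primary chloride, driven by precipitation of NaCl, with the lactone and the silyl ether inert.

Step 8
Reactants: 12 (5R,6R)-5-[(tert-butyldimethylsilyl)oxy]-6-[(2R,4R)-5-iodo-4-methylpentan-2-yl]oxan-2-one; 13 (E)-2-bromobut-2-ene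
Product: 15 (5R,6R)-5-[(tert-butyldimethylsilyl)oxy]-6-[(2R,4R,6E)-4,6-dimethyloct-6-en-2-yl]oxan-2-one, via alkylzinc iodide 14 (not isolated)
Conditions: Zn dust, LiCl, THF, 40 °C; then 13, Pd(OAc)2 (3 mol%), SPhos (6 mol%), rt to 40 °C
Reagents that add atoms: none
Why: zinc insertion into the primary iodide tolerates the lactone, and the Negishi coupling with the alkenyl bromide under zerovalent palladium catalysis keeps the alkene geometry, forming C10–C11 and the (E)-trisubstituted alkene.

Step 9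
Reactants: 15 (5R,6R)-5-[(tert-butyldimethylsilyl)oxy]-6-[(2R,4R,6E)-4,6-dimethyloct-6-en-2-yl]oxan-2-one
Product: 16 (5R,6R)-6-[(2R,4R,6E)-4,6-dimethyloct-6-en-2-yl]-5-hydroxyoxan-2-one
Conditions: HF·pyridine, pyridine, THF, 0 °C
Reagents that add atoms: none
Why: fluoride cleavage of the secondary silyl ether under buffered, weakly acidic conditions chosen to spare the hydroxy δ-lactone, which is acylated at once.

Step 10
Reactants: 16 (5R,6R)-6-[(2R,4R,6E)-4,6-dimethyloct-6-en-2-yl]-5-hydroxyoxan-2-one; 17 (diethoxyphosphoryl)acetic acid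
Product: 18 (2R,3R)-2-[(2R,4R,6E)-4,6-dimethyloct-6-en-2-yl]-6-oxooxan-3-yl (diethoxyphosphoryl)acetate
Conditions: DCC, DMAP (5 mol%), CH2Cl2, 0 °C
Reagents that add atoms: none
Why: Steglich-type esterification in which the small, DCC-activated phosphonoacetic acid acylates the C5 hydroxyl quickly, so the δ-lactone has little time to contract to the γ-lactone.

Step 11
Reactants: 19 furan-2(5H)-one; 20 (2-methylprop-1-en-1-yl)boronic acid
Product: 21 (R)-4-(2-methylprop-1-en-1-yl)oxolan-2-one
Conditions: [Rh(OH)((R)-BINAP)]2 (1.5 mol%), dioxane/H2O 10:1, 40 °C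
Reagents that add atoms: none
Why: Hayashi–Miyaura reaction, the rhodium-catalysed enantioselective 1,4-addition of an alkenylboronic acid to the butenolide, with (R)-BINAP chosen by analogy with cyclic enones to give the (R)-lactone and so the only stereocentre of the acyl chain.

Step 12
Reactants: 21 (R)-4-(2-methylprop-1-en-1-yl)oxolan-2-one
Product: 22 (R)-2-(2-methylprop-1-en-1-yl)butane-1,4-diol
Conditions: LiAlH4, THF, 0 °C to rt
Reagents that add atoms: none
Why: hydride reduction of the lactone to the 1,4-diol, which turns the ring CH2O arm and the CH2C(=O) arm into the two different hydroxyalkyl arms without touching the stereocentre.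

Step 13
Reactants: 22 (R)-2-(2-methylprop-1-en-1-yl)butane-1,4-diol
Product: 23 (R)-1,4-bis[(tert-butyldimethylsilyl)oxy]-2-(2-methylprop-1-en-1-yl)butane
Conditions: TBSCl, imidazole, DMF, rt
Reagents that add atoms: tert-butyldimethylsilyl chloride, CC(C)(C)[Si](C)(C)Cl
Why: standard silylation of both primary alcohols.

Step 14
Reactants: 23 (R)-1,4-bis[(tert-butyldimethylsilyl)oxy]-2-(2-methylprop-1-en-1-yl)butane
Product: 25 (2E,4R)-6-[(tert-butyldimethylsilyl)oxy]-4-{[(tert-butyldimethylsilyl)oxy]methyl}-2-methylhex-2-enal, via allylic alcohol 24 (not isolated)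
Conditions: SeO2 (cat.), t-BuOOH, salicylic acid (cat.), CH2Cl2, rt; then MnO2, CH2Cl2, rt
Reagents that add atoms: tert-butyl hydroperoxide, CC(C)(C)OO
Why: allylic oxidation by SeO2 (ene reaction, then [2,3]-sigmatropic shift) attacks the (E)-methyl group of the trisubstituted alkene selectively and MnO2 oxidises the allylic alcohol to the (E)-enal, while the stereocentre, on the less substituted alkene carbon, is not involved.

Step 15
Reactants: 18 (2R,3R)-2-[(2R,4R,6E)-4,6-dimethyloct-6-en-2-yl]-6-oxooxan-3-yl (diethoxyphosphoryl)acetate; 25 (2E,4R)-6-[(tert-butyldimethylsilyl)oxy]-4-{[(tert-butyldimethylsilyl)oxy]methyl}-2-methylhex-2-enal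
Product: 26 (2R,3R)-2-[(2R,4R,6E)-4,6-dimethyloct-6-en-2-yl]-6-oxooxan-3-yl (2E,4E,6R)-8-[(tert-butyldimethylsilyl)oxy]-6-{[(tert-butyldimethylsilyl)oxy]methyl}-4-methylocta-2,4-dienoate
Conditions: LiCl, DBU, MeCN, 0 °C to rt
Reagents that add atoms: none
Why: Horner–Wadsworth–Emmons olefination of the lithium-chelated phosphonate with the enal should give the (2E)-alkene and complete the (2E,4E)-dienoate on O5, the mild amine base leaving the lactone and the epimerisable positions alone.

Step 16
Reactants: 26 (2R,3R)-2-[(2R,4R,6E)-4,6-dimethyloct-6-en-2-yl]-6-oxooxan-3-yl (2E,4E,6R)-8-[(tert-butyldimethylsilyl)oxy]-6-{[(tert-butyldimethylsilyl)oxy]methyl}-4-methylocta-2,4-dienoate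
Product: 27 (2R,3R)-2-[(2R,4R,6E)-4,6-dimethyloct-6-en-2-yl]-6-oxooxan-3-yl (2E,4E,6R)-8-hydroxy-6-(hydroxymethyl)-4-methylocta-2,4-dienoate (target)
Conditions: HF·pyridine, pyridine, THF, 0 °C to rt
Reagents that add atoms: none
Why: buffered HF·pyridine should remove both primary silyl ethers without acyl migration or lactone opening.

Compound list
1 | (S)-3-bromo-2-methylpropan-1-ol | OC[C@H](C)CBr | starting material
2 | (S)-1-bromo-3-chloro-2-methylpropane | ClC[C@H](C)CBr | intermediate
3 | (R)-5-chloro-4-methylpent-1-yne | ClC[C@H](C)CC#C | intermediate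
4 | tert-butyl 4-oxobutanoate | CC(C)(C)OC(=O)CCC=O | starting material
5 | dicyclohexyl[(1E,4R)-5-chloro-4-methylpent-1-en-1-yl]borane | ClC[C@H](C)C/C=C/B(C1CCCCC1)C1CCCCC1 | intermediate (not isolated)
6 | [(1E,4R)-5-chloro-4-methylpent-1-en-1-yl](methyl)zinc | ClC[C@H](C)C/C=C/[Zn]C | intermediate (not isolated)
7 | tert-butyl (4R,5E,8R)-9-chloro-4-hydroxy-8-methylnon-5-enoate | CC(C)(C)OC(=O)CC[C@@H](O)/C=C/C[C@@H](C)CCl | intermediate
8 | tert-butyl (4R,5E,8R)-4-[(tert-butyldimethylsilyl)oxy]-9-chloro-8-methylnon-5-enoate | CC(C)(C)OC(=O)CC[C@@H](O[Si](C)(C)C(C)(C)C)/C=C/C[C@@H](C)CCl | intermediate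
9 | tert-butyl (4R)-4-[(tert-butyldimethylsilyl)oxy]-4-{(1S,2R)-2-[(2R)-3-chloro-2-methylpropyl]cyclopropyl}butanoate | CC(C)(C)OC(=O)CC[C@@H](O[Si](C)(C)C(C)(C)C)[C@H]1C[C@@H]1C[C@@H](C)CCl | intermediate
10 | {(2R,4R)-2-[(2R,3R)-3-[(tert-butyldimethylsilyl)oxy]-6-oxooxan-2-yl]-5-chloro-4-methylpentyl}mercury trifluoroacetate | ClC[C@H](C)C[C@@H](C[Hg]OC(=O)C(F)(F)F)[C@H]1OC(=O)CC[C@H]1O[Si](C)(C)C(C)(C)C | intermediate (not isolated)
11 | (5R,6R)-5-[(tert-butyldimethylsilyl)oxy]-6-[(2R,4R)-5-chloro-4-methylpentan-2-yl]oxan-2-one | ClC[C@H](C)C[C@@H](C)[C@H]1OC(=O)CC[C@H]1O[Si](C)(C)C(C)(C)C | intermediate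
12 | (5R,6R)-5-[(tert-butyldimethylsilyl)oxy]-6-[(2R,4R)-5-iodo-4-methylpentan-2-yl]oxan-2-one | IC[C@H](C)C[C@@H](C)[C@H]1OC(=O)CC[C@H]1O[Si](C)(C)C(C)(C)C | intermediate
13 | (E)-2-bromobut-2-ene | C/C=C(\C)Br | starting material
14 | {(2R,4R)-4-[(2R,3R)-3-[(tert-butyldimethylsilyl)oxy]-6-oxooxan-2-yl]-2-methylpentyl}zinc iodide | I[Zn]C[C@H](C)C[C@@H](C)[C@H]1OC(=O)CC[C@H]1O[Si](C)(C)C(C)(C)C | intermediate (not isolated)
15 | (5R,6R)-5-[(tert-butyldimethylsilyl)oxy]-6-[(2R,4R,6E)-4,6-dimethyloct-6-en-2-yl]oxan-2-one | C/C=C(\C)C[C@H](C)C[C@@H](C)[C@H]1OC(=O)CC[C@H]1O[Si](C)(C)C(C)(C)C | intermediate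
16 | (5R,6R)-6-[(2R,4R,6E)-4,6-dimethyloct-6-en-2-yl]-5-hydroxyoxan-2-one | C/C=C(\C)C[C@H](C)C[C@@H](C)[C@H]1OC(=O)CC[C@H]1O | intermediate
17 | (diethoxyphosphoryl)acetic acid | OC(=O)CP(=O)(OCC)OCC | starting material
18 | (2R,3R)-2-[(2R,4R,6E)-4,6-dimethyloct-6-en-2-yl]-6-oxooxan-3-yl (diethoxyphosphoryl)acetate | C/C=C(\C)C[C@H](C)C[C@@H](C)[C@H]1OC(=O)CC[C@H]1OC(=O)CP(=O)(OCC)OCC | intermediate
19 | furan-2(5H)-one | O=C1OCC=C1 | starting material
20 | (2-methylprop-1-en-1-yl)boronic acid | CC(C)=CB(O)O | starting material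
21 | (R)-4-(2-methylprop-1-en-1-yl)oxolan-2-one | CC(C)=C[C@@H]1COC(=O)C1 | intermediate
22 | (R)-2-(2-methylprop-1-en-1-yl)butane-1,4-diol | CC(C)=C[C@H](CO)CCO | intermediate
23 | (R)-1,4-bis[(tert-butyldimethylsilyl)oxy]-2-(2-methylprop-1-en-1-yl)butane | CC(C)=C[C@H](CO[Si](C)(C)C(C)(C)C)CCO[Si](C)(C)C(C)(C)C | intermediate
24 | (2E,4R)-6-[(tert-butyldimethylsilyl)oxy]-4-{[(tert-butyldimethylsilyl)oxy]methyl}-2-methylhex-2-en-1-ol | OC/C(C)=C/[C@H](CO[Si](C)(C)C(C)(C)C)CCO[Si](C)(C)C(C)(C)C | intermediate (not isolated)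
25 | (2E,4R)-6-[(tert-butyldimethylsilyl)oxy]-4-{[(tert-butyldimethylsilyl)oxy]methyl}-2-methylhex-2-enal | O=C/C(C)=C/[C@H](CO[Si](C)(C)C(C)(C)C)CCO[Si](C)(C)C(C)(C)C | intermediate
26 | (2R,3R)-2-[(2R,4R,6E)-4,6-dimethyloct-6-en-2-yl]-6-oxooxan-3-yl (2E,4E,6R)-8-[(tert-butyldimethylsilyl)oxy]-6-{[(tert-butyldimethylsilyl)oxy]methyl}-4-methylocta-2,4-dienoate | C/C=C(\C)C[C@H](C)C[C@@H](C)[C@H]1OC(=O)CC[C@H]1OC(=O)/C=C/C(C)=C/[C@H](CO[Si](C)(C)C(C)(C)C)CCO[Si](C)(C)C(C)(C)C | intermediate
27 | (2R,3R)-2-[(2R,4R,6E)-4,6-dimethyloct-6-en-2-yl]-6-oxooxan-3-yl (2E,4E,6R)-8-hydroxy-6-(hydroxymethyl)-4-methylocta-2,4-dienoate | C/C=C(\C)C[C@H](C)C[C@@H](C)[C@H]1OC(=O)CC[C@H]1OC(=O)/C=C/C(C)=C/[C@H](CO)CCO | target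

Total step count: 16. Longest linear sequence: 12 steps (steps 1 to 10, then 15 and 16).

Steps most likely to fail

1. Step 6. The ring opening may lose regiocontrol: external trifluoroacetate may add at C7, which is electronically favoured because the silyloxy group deactivates C6, or the ester may participate so slowly that acid strips the silyl ether. The fallback replaces the ester by an N,N-dimethyl amide, whose oxygen is a much stronger neighbouring group, so that closure through an iminium ether should outrun external capture. It sets out from 7. Acid-catalysed lactonisation (p-TsOH, toluene) should give the γ-lactone (5R)-5-[(1E,4R)-5-chloro-4-methylpent-1-en-1-yl]oxolan-2-one F1. Aminolysis with the aluminium amide from AlMe3 and Me2NH·HCl should give the hydroxy amide (4R,5E,8R)-9-chloro-4-hydroxy-N,N,8-trimethylnon-5-enamide F2. Silylation (TBSCl, imidazole) should give (4R,5E,8R)-4-[(tert-butyldimethylsilyl)oxy]-9-chloro-N,N,8-trimethylnon-5-enamide F3. Cyclopropanation as in step 5 should give (4R)-4-[(tert-butyldimethylsilyl)oxy]-4-{(1S,2R)-2-[(2R)-3-chloro-2-methylpropyl]cyclopropyl}-N,N-dimethylbutanamide F4. Hg(OCOCF3)2 should then close the ring through the amide oxygen to the mercurated iminium ether {(2R,4R)-2-[(2R,3R)-3-[(tert-butyldimethylsilyl)oxy]-6-(dimethyliminio)oxan-2-yl]-5-chloro-4-methylpentyl}mercury trifluoroacetate, trifluoroacetate salt F5. Water hydrolyses F5 to 10, where the fallback comes back to the route before the tin hydride reduction to 11.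

2. Step 5. The non-directed cyclopropanation may show poor facial selectivity or be slow on the hindered silyl ether, with Lewis-acid loss of the tert-butyl ester on long exposure. The fallback uses hydroxyl direction and then inverts C5. It sets out from 3 and 4. Step 3 run with (+)-MIB should give tert-butyl (4S,5E,8R)-9-chloro-4-hydroxy-8-methylnon-5-enoate F6. Hydroxyl-directed Simmons–Smith cyclopropanation (Et2Zn, CH2I2, CH2Cl2) should give the syn product tert-butyl (4S)-4-{(1S,2R)-2-[(2R)-3-chloro-2-methylpropyl]cyclopropyl}-4-hydroxybutanoate F7, in which both ring centres are already those of 9. Mitsunobu inversion (4-nitrobenzoic acid, PPh3, DIAD) should give (1R)-4-tert-butoxy-1-{(1S,2R)-2-[(2R)-3-chloro-2-methylpropyl]cyclopropyl}-4-oxobutyl 4-nitrobenzoate F8. Methanolysis (K2CO3, MeOH, 0 °C) should give tert-butyl (4R)-4-{(1S,2R)-2-[(2R)-3-chloro-2-methylpropyl]cyclopropyl}-4-hydroxybutanoate F9, and silylation as in step 4 returns to 9.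

3. Step 9. The free cis-5-hydroxy δ-lactone may contract to the γ-lactone during desilylation or before it is acylated. The fallback never frees the hydroxyl group. It sets out from 15: direct conversion of the silyl ether into an ester with bromoacetyl bromide and catalytic SnBr2 (CH2Cl2, rt) should give (2R,3R)-2-[(2R,4R,6E)-4,6-dimethyloct-6-en-2-yl]-6-oxooxan-3-yl bromoacetate F10. A Michaelis–Arbuzov reaction with P(OEt)3 (90 °C) then returns to 18.

Further compounds
F1 | step 6 | (5R)-5-[(1E,4R)-5-chloro-4-methylpent-1-en-1-yl]oxolan-2-one | O=C1CC[C@@H](O1)/C=C/C[C@@H](C)CCl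
F2 | step 6 | (4R,5E,8R)-9-chloro-4-hydroxy-N,N,8-trimethylnon-5-enamide | CN(C)C(=O)CC[C@@H](O)/C=C/C[C@@H](C)CCl
F3 | step 6 | (4R,5E,8R)-4-[(tert-butyldimethylsilyl)oxy]-9-chloro-N,N,8-trimethylnon-5-enamide | CN(C)C(=O)CC[C@@H](O[Si](C)(C)C(C)(C)C)/C=C/C[C@@H](C)CCl
F4 | step 6 | (4R)-4-[(tert-butyldimethylsilyl)oxy]-4-{(1S,2R)-2-[(2R)-3-chloro-2-methylpropyl]cyclopropyl}-N,N-dimethylbutanamide | CN(C)C(=O)CC[C@@H](O[Si](C)(C)C(C)(C)C)[C@H]1C[C@@H]1C[C@@H](C)CCl
F5 | step 6 | {(2R,4R)-2-[(2R,3R)-3-[(tert-butyldimethylsilyl)oxy]-6-(dimethyliminio)oxan-2-yl]-5-chloro-4-methylpentyl}mercury trifluoroacetate, trifluoroacetate salt | ClC[C@H](C)C[C@@H](C[Hg]OC(=O)C(F)(F)F)[C@H]1OC(=[N+](C)C)CC[C@H]1O[Si](C)(C)C(C)(C)C.[O-]C(=O)C(F)(F)F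
F6 | step 5 | tert-butyl (4S,5E,8R)-9-chloro-4-hydroxy-8-methylnon-5-enoate | CC(C)(C)OC(=O)CC[C@H](O)/C=C/C[C@@H](C)CCl
F7 | step 5 | tert-butyl (4S)-4-{(1S,2R)-2-[(2R)-3-chloro-2-methylpropyl]cyclopropyl}-4-hydroxybutanoate | CC(C)(C)OC(=O)CC[C@H](O)[C@H]1C[C@@H]1C[C@@H](C)CCl
F8 | step 5 | (1R)-4-tert-butoxy-1-{(1S,2R)-2-[(2R)-3-chloro-2-methylpropyl]cyclopropyl}-4-oxobutyl 4-nitrobenzoate | CC(C)(C)OC(=O)CC[C@@H](OC(=O)c1ccc(cc1)[N+](=O)[O-])[C@H]1C[C@@H]1C[C@@H](C)CCl
F9 | step 5 | tert-butyl (4R)-4-{(1S,2R)-2-[(2R)-3-chloro-2-methylpropyl]cyclopropyl}-4-hydroxybutanoate | CC(C)(C)OC(=O)CC[C@@H](O)[C@H]1C[C@@H]1C[C@@H](C)CCl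
F10 | step 9 | (2R,3R)-2-[(2R,4R,6E)-4,6-dimethyloct-6-en-2-yl]-6-oxooxan-3-yl bromoacetate | C/C=C(\C)C[C@H](C)C[C@@H](C)[C@H]1OC(=O)CC[C@H]1OC(=O)CBr
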